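The 1,2-dioxane ring (O1, O2, C3–C6) is split into two three-atom halves. C6–O1–O2 is a silylperoxycarbenium ion drawn from the side-chain ketone. C5–C4–C3 is an aldehyde homoenolate stored in an enantiopure trans-1-ethyl-2-methoxycyclopropane. One formal [3+3] annulation joins C5 to C6 and O2 to C3: the cation opens the cyclopropane at its CH2 corner, and the oxocarbenium ion released at C3 is captured by the silylperoxy oxygen. The step exploits the two oxygen-bearing ring carbons C3 and C6 flanking C4–C5, and the C4 ethyl stereocentre travels untouched inside the cyclopropane. The precursor pair is an acyclic peroxyketal and a three-membered ring. A ketene silyl acetal then replaces the C3 methoxy group.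

Key step: step 10

Numbering: C1 is the ester carbonyl and C2 its CH2. The ring holds C3 (O-bearing CH), C4 (CH–Et), C5 (CH2), C6 (quaternary), O1 (on C6) and O2 (on C3). The side chain is C7–C14, with ethyl on C8 and methyl on C10.

Assumption: the sense of induction of the ferrocenyl diphosphine (steps 1 and 4), the tartramide (step 8) and the imidodiphosphorimidate (step 10) is assumed as drawn. Each antipode is equally accessible and would be swapped in if the sense proves opposite.

Step 1
Reactants: 1 methyl (E)-but-2-enoate; 2 n-butylmagnesium bromide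
Product: 3 methyl (S)-3-methylheptanoate
Conditions: CuBr·SMe2 (1 mol %), (R)-1-[(S)-2-(diphenylphosphino)ferrocenyl]ethyldicyclohexylphosphine (1.2 mol %), t-BuOMe, −75 °C; then 1 M aq HCl
Reagents that add atoms: none
Why: Copper-catalysed asymmetric conjugate addition of a Grignard reagent to an (E)-enoate, in which the chiral diphosphine–CuBr complex selects the alkene face and sets C10 as (S).

Step 2
Reactants: 3 methyl (S)-3-methylheptanoate
Product: 4 (S)-3-methylheptanal
Conditions: i-Bu2AlH (1.05 equiv), CH2Cl2, −78 °C; then MeOH, aq potassium sodium tartrate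
Reagents that add atoms: none
Why: Partial ester reduction with i-Bu2AlH, whose tetrahedral aluminium adduct persists at −78 °C and releases the aldehyde only on work-up, while the β-stereocentre cannot epimerise.

Step 3
Reactants: 4 (S)-3-methylheptanal; 5 diethyl (2-oxobutyl)phosphonate
Product: 6 (4E,7S)-7-methylundec-4-en-3-one
Conditions: NaH, THF, 0 °C to 20 °C
Reagents that add atoms: none
Why: Horner–Wadsworth–Emmons olefination with a stabilised β-ketophosphonate anion, which should give the (E)-enone under thermodynamic control of the elimination.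

Step 4
Reactants: 6 (4E,7S)-7-methylundec-4-en-3-one; 7 ethylmagnesium bromide
Product: 8 (5S,7S)-5-ethyl-7-methylundecan-3-one
Conditions: CuBr·SMe2 (5 mol %), (S)-1-[(R)-2-(diphenylphosphino)ferrocenyl]ethyldicyclohexylphosphine (6 mol %), t-BuOMe, −75 °C; then 1 M aq HCl
Reagents that add atoms: none
Why: Copper-catalysed asymmetric conjugate addition of a Grignard reagent to an acyclic enone, in which the catalyst and not the remote C10 centre controls the face and sets C8 as (S).

Step 5
Reactants: 8 (5S,7S)-5-ethyl-7-methylundecan-3-one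
Product: 9 (5S,7S)-5-ethyl-3-hydroperoxy-3-methoxy-7-methylundecane (C3 epimers)
Conditions: 30% aq H2O2 (4 equiv), I2 (10 mol %), MeOH, 20 °C
Reagents that add atoms: hydrogen peroxide OO; methanol CO
Why: Iodine-catalysed perhydrolysis of a ketone in methanol gives the α-methoxy hydroperoxide, and its new centre needs no control because step 10 planarises it.

Step 6
Reactants: 9 (5S,7S)-5-ethyl-3-hydroperoxy-3-methoxy-7-methylundecane
Product: 10 triethyl{[(5S,7S)-5-ethyl-3-methoxy-7-methylundecan-3-yl]peroxy}silane (C3 epimers)
Conditions: Et3SiCl, imidazole, CH2Cl2, 0 °C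
Reagents that add atoms: chlorotriethylsilane CC[Si](Cl)(CC)CC
Why: O-silylation of a hydroperoxide under mild base, which masks the acidic OOH proton and installs the silyl group that later leaves from O2.

Step 7
Reactants: 11 (E)-but-1-en-1-ylboronic acid; 12 (2S,3S)-2,3-dihydroxy-N,N,N',N'-tetramethylbutanediamide
Product: 13 (4S,5S)-2-[(E)-but-1-en-1-yl]-N,N,N',N'-tetramethyl-1,3,2-dioxaborolane-4,5-dicarboxamide
Conditions: 4 Å molecular sieves, CH2Cl2, 20 °C
Reagents that add atoms: none
Why: Condensation of a boronic acid with a 1,2-diol to the cyclic boronic ester, driven by removal of water.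

Step 8
Reactants: 13 (4S,5S)-2-[(E)-but-1-en-1-yl]-N,N,N',N'-tetramethyl-1,3,2-dioxaborolane-4,5-dicarboxamide
Product: 15 (1S,2S)-2-ethylcyclopropan-1-ol, via cyclopropylboronate 14 (not isolated)
Conditions: Zn–Cu couple, CH2I2, Et2O, reflux; then 30% aq H2O2, KHCO3, THF, 0 °C
Reagents that add atoms: diiodomethane ICI; hydrogen peroxide OO
Why: Auxiliary-controlled Simmons–Smith cyclopropanation, stereospecific so that the (E)-alkene gives the trans ring and face-selective through the amide groups of the tartramide that bind the zinc carbenoid, followed by stereoretentive oxidation of the C–B bond, which together set the future C4.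

Step 9
Reactants: 15 (1S,2S)-2-ethylcyclopropan-1-ol
Product: 16 (1S,2S)-1-ethyl-2-methoxycyclopropane
Conditions: NaH, MeI, diglyme, 0 °C to 20 °C; product distilled out
Reagents that add atoms: iodomethane CI
Why: Williamson etherification of the cyclopropoxide in an aprotic medium, where ring opening has no proton source and no bond to a stereocentre is broken.

Step 10
Reactants: 10 triethyl{[(5S,7S)-5-ethyl-3-methoxy-7-methylundecan-3-yl]peroxy}silane; 16 (1S,2S)-1-ethyl-2-methoxycyclopropane (2 equiv)
Product: 19 (4S,6S)-4,6-diethyl-6-[(2S,4S)-2-ethyl-4-methyloctyl]-3-methoxy-1,2-dioxane (C3 anomers), via silylperoxycarbenium ion 17 (not isolated), via ring-opened oxocarbenium ion 18 (not isolated)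
Conditions: confined chiral imidodiphosphorimidate Brønsted acid (IDPi, BINOL-derived, 3,3'-aryl groups, N-triflyl; 5 mol %), 4 Å molecular sieves, toluene–CH2Cl2, −78 °C
Reagents that add atoms: none
Why: Proposed new method: the chiral acid ionises the methoxy group of 10 to the silylperoxycarbenium ion 17, the oxygen-activated C3–C5 σ-bond of 16 attacks its C6 through the unsubstituted corner C5, and the methoxy-stabilised oxocarbenium ion 18 set free at C3 is captured by O2 with loss of the triethylsilyl cation, which silylates the methoxy group of the next molecule of 10 and so carries the chain. The closest known reaction types are the Lewis acid-mediated [3+2] annulation of triethylsilylperoxycarbenium ions with alkenes to 1,2-dioxolanes, the formal [3+3] annulation of nitrones with donor–acceptor cyclopropanes and the homoaldol opening of oxygen-substituted cyclopropanes by activated carbonyl compounds. The single new ring, the 1,2-dioxane, closes in the 6-exo-trig mode at C3. C4 takes no part and keeps the configuration of 16, C3 forms as an anomeric mixture that step 11 erases, and C6 is set by the confined chiral counteranion paired with 17, by analogy with silylium-type asymmetric counteranion-directed additions to dialkyl ketones in which such anions tell an ethyl group from its alkyl neighbour. The step needs cleavage of C3–C5 and not of C3–C4, which the donor oxygen on C3 and the steric demand of the tertiary cation for the CH2 corner secure, and loss of methoxide and not of silylperoxide from 10, which the higher basicity and silicon affinity of the methoxy oxygen secure. Facial selectivity at C6 cannot come from the substrate, because ethyl and the side-chain CH2 are sterically alike, and therefore rests on the catalyst.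

Step 11
Reactants: 19 (4S,6S)-4,6-diethyl-6-[(2S,4S)-2-ethyl-4-methyloctyl]-3-methoxy-1,2-dioxane; 20 tert-butyl[(1-methoxyethenyl)oxy]dimethylsilane
Product: 22 methyl 2-{(3S,4S,6S)-4,6-diethyl-6-[(2S,4S)-2-ethyl-4-methyloctyl]-1,2-dioxan-3-yl}acetate (target), via 1,2-dioxan-3-ylium ion 21 (not isolated)
Conditions: Me3SiOTf (20 mol %), CH2Cl2, −78 °C
Reagents that add atoms: none
Why: Mukaiyama-type substitution of a cyclic peroxyacetal, in which the silyl triflate ionises the methoxy group to cation 21, whose half-chair keeps both ethyl groups pseudo-equatorial because the alternative suffers a 1,3-diaxial ethyl–ethyl clash, and stereoelectronically preferred axial attack of 20 through a chair-like transition state places the acetate arm on C3 cis to the C4 ethyl group, which is the (3S) configuration.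

Compound list
1 | methyl (E)-but-2-enoate | C/C=C/C(=O)OC | starting material
2 | n-butylmagnesium bromide | CCCC[Mg]Br | starting material
3 | methyl (S)-3-methylheptanoate | CCCC[C@H](C)CC(=O)OC | intermediate
4 | (S)-3-methylheptanal | CCCC[C@H](C)CC=O | intermediate
5 | diethyl (2-oxobutyl)phosphonate | CCOP(=O)(CC(=O)CC)OCC | starting material
6 | (4E,7S)-7-methylundec-4-en-3-one | CCCC[C@H](C)C/C=C/C(=O)CC | intermediate
7 | ethylmagnesium bromide | CC[Mg]Br | starting material
8 | (5S,7S)-5-ethyl-7-methylundecan-3-one | CCCC[C@H](C)C[C@H](CC)CC(=O)CC | intermediate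
9 | (5S,7S)-5-ethyl-3-hydroperoxy-3-methoxy-7-methylundecane (C3 epimers) | CCCC[C@H](C)C[C@H](CC)CC(CC)(OC)OO | intermediate
10 | triethyl{[(5S,7S)-5-ethyl-3-methoxy-7-methylundecan-3-yl]peroxy}silane (C3 epimers) | CCCC[C@H](C)C[C@H](CC)CC(CC)(OC)OO[Si](CC)(CC)CC | intermediate
11 | (E)-but-1-en-1-ylboronic acid | CC/C=C/B(O)O | starting material
12 | (2S,3S)-2,3-dihydroxy-N,N,N',N'-tetramethylbutanediamide | CN(C)C(=O)[C@@H](O)[C@H](O)C(=O)N(C)C | starting material
13 | (4S,5S)-2-[(E)-but-1-en-1-yl]-N,N,N',N'-tetramethyl-1,3,2-dioxaborolane-4,5-dicarboxamide | CC/C=C/B1O[C@@H]([C@H](O1)C(=O)N(C)C)C(=O)N(C)C | intermediate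
14 | (4S,5S)-2-[(1S,2S)-2-ethylcyclopropyl]-N,N,N',N'-tetramethyl-1,3,2-dioxaborolane-4,5-dicarboxamide | CC[C@H]1C[C@@H]1B2O[C@@H]([C@H](O2)C(=O)N(C)C)C(=O)N(C)C | intermediate
15 | (1S,2S)-2-ethylcyclopropan-1-ol | CC[C@H]1C[C@@H]1O | intermediate
16 | (1S,2S)-1-ethyl-2-methoxycyclopropane | CC[C@H]1C[C@@H]1OC | intermediate
17 | silylperoxycarbenium ion, [(5S,7S)-5-ethyl-7-methylundecan-3-ylidene](triethylsilyloxy)oxonium | CCCC[C@H](C)C[C@H](CC)CC(CC)=[O+]O[Si](CC)(CC)CC | intermediate
18 | ring-opened oxocarbenium ion, O-methyl oxonium of (2S,4S,6S,8S)-2,4,6-triethyl-8-methyl-4-(triethylsilylperoxy)dodecanal | CCCC[C@H](C)C[C@H](CC)C[C@](CC)(OO[Si](CC)(CC)CC)C[C@H](CC)C=[O+]C | intermediate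
19 | (4S,6S)-4,6-diethyl-6-[(2S,4S)-2-ethyl-4-methyloctyl]-3-methoxy-1,2-dioxane (C3 anomers) | CCCC[C@H](C)C[C@H](CC)C[C@@]1(CC)C[C@H](CC)C(OC)OO1 | intermediate
20 | tert-butyl[(1-methoxyethenyl)oxy]dimethylsilane | C=C(OC)O[Si](C)(C)C(C)(C)C | starting material
21 | (4S,6S)-4,6-diethyl-6-[(2S,4S)-2-ethyl-4-methyloctyl]-1,2-dioxan-3-ylium ion | CCCC[C@H](C)C[C@H](CC)C[C@@]1(CC)C[C@H](CC)C=[O+]O1 | intermediate
22 | methyl 2-{(3S,4S,6S)-4,6-diethyl-6-[(2S,4S)-2-ethyl-4-methyloctyl]-1,2-dioxan-3-yl}acetate | CCCC[C@H](C)C[C@H](CC)C[C@@]1(CC)C[C@H](CC)[C@H](CC(=O)OC)OO1 | target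

Total step count: 11. Longest linear sequence: 8 steps (steps 1–6, 10 and 11). The cyclopropane branch (steps 7–9) joins at step 10.

Steps most likely to fail

1. Step 10.
- **What may go wrong:** opening of the cyclopropane may be slower than O–O heterolysis or proton loss of the cation. The acid may isomerise the cyclopropane. Facial discrimination at C6 by the counteranion may be insufficient.
- **Fallback (from 15 and 8, back at 19):** it uses known chemistry, builds the two bonds in separate operations and gives up control at C6. Electrophilic ring opening of cyclopropanol 15 with N-bromosuccinimide at the CH2 corner should give (R)-2-(bromomethyl)butanal F1. This is acetalised at once with trimethyl orthoformate and acid to (R)-2-(bromomethyl)-1,1-dimethoxybutane F2. Magnesium insertion below 25 °C gives [(R)-2-(dimethoxymethyl)butyl]magnesium bromide F3. In the presence of CeCl3, F3 adds to ketone 8 to give (2S,6S,8S)-2,4,6-triethyl-1,1-dimethoxy-8-methyldodecan-4-ol F4 as C4 epimers. Acid-catalysed substitution of the tertiary alcohol with ethereal H2O2 gives (2S,6S,8S)-2,4,6-triethyl-4-hydroperoxy-1,1-dimethoxy-8-methyldodecane F5. Under the same acid F5 closes onto the acetal to 19, and the C6 epimers are then separated by chromatography.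

2. Step 11.
- **What may go wrong:** the very reactive ketene acetal may erode the axial selectivity at C3. The cation may lose the C4 proton, and the O–O bond may be cleaved by the Lewis acid.
- **Fallback (from 19, back at 22):** the much less reactive allyltrimethylsilane with SnCl4 at −78 °C should follow the stereoelectronic preference more closely. It should give (3S,4S,6S)-3-allyl-4,6-diethyl-6-[(2S,4S)-2-ethyl-4-methyloctyl]-1,2-dioxane F6. Ozonolysis with Me2S work-up gives 2-{(3S,4S,6S)-4,6-diethyl-6-[(2S,4S)-2-ethyl-4-methyloctyl]-1,2-dioxan-3-yl}acetaldehyde F7. Pinnick oxidation gives the corresponding acetic acid F8, and Me3SiCHN2 in methanol–toluene gives 22.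

3. Step 5.
- **What may go wrong:** perketalisation of the acyclic, β-branched ketone may stay incomplete. Exchange may also run on to the geminal bis-hydroperoxide stage.
- **Fallback (from 8, back at 9):** Wittig methylenation with Ph3P=CH2 gives (5S,7S)-5-ethyl-7-methyl-3-methylideneundecane F9. Ozonolysis of F9 in MeOH–CH2Cl2 at −78 °C cleaves towards the more substituted carbonyl oxide, which methanol traps to give 9.

Further compounds
F1 | step 10 | (R)-2-(bromomethyl)butanal | BrC[C@H](CC)C=O
F2 | step 10 | (R)-2-(bromomethyl)-1,1-dimethoxybutane | BrC[C@H](CC)C(OC)OC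
F3 | step 10 | [(R)-2-(dimethoxymethyl)butyl]magnesium bromide | Br[Mg]C[C@H](CC)C(OC)OC
F4 | step 10 | (2S,6S,8S)-2,4,6-triethyl-1,1-dimethoxy-8-methyldodecan-4-ol (C4 epimers) | CCCC[C@H](C)C[C@H](CC)CC(O)(CC)C[C@H](CC)C(OC)OC
F5 | step 10 | (2S,6S,8S)-2,4,6-triethyl-4-hydroperoxy-1,1-dimethoxy-8-methyldodecane (C4 epimers) | CCCC[C@H](C)C[C@H](CC)CC(CC)(OO)C[C@H](CC)C(OC)OC
F6 | step 11 | (3S,4S,6S)-3-allyl-4,6-diethyl-6-[(2S,4S)-2-ethyl-4-methyloctyl]-1,2-dioxane | CCCC[C@H](C)C[C@H](CC)C[C@@]1(CC)C[C@H](CC)[C@H](CC=C)OO1
F7 | step 11 | 2-{(3S,4S,6S)-4,6-diethyl-6-[(2S,4S)-2-ethyl-4-methyloctyl]-1,2-dioxan-3-yl}acetaldehyde | CCCC[C@H](C)C[C@H](CC)C[C@@]1(CC)C[C@H](CC)[C@H](CC=O)OO1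
F8 | step 11 | 2-{(3S,4S,6S)-4,6-diethyl-6-[(2S,4S)-2-ethyl-4-methyloctyl]-1,2-dioxan-3-yl}acetic acid | CCCC[C@H](C)C[C@H](CC)C[C@@]1(CC)C[C@H](CC)[C@H](CC(=O)O)OO1
F9 | step 5 | (5S,7S)-5-ethyl-7-methyl-3-methylideneundecane | CCCC[C@H](C)C[C@H](CC)CC(=C)CC
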